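## Retrosynthetic overview

1. Pestallic acid P ⇒ ester hydrolysis and acetonide removal; the C1 heptenyl group ⇒ Suzuki coupling at a vinyl C–Br bond; the C2 CH2OH group ⇒ Stille coupling at a vinyl C–I bond.
2. The C5 side chain and the free C6 hydroxyl ⇒ Wittig olefination of a lactol ⇒ cis-fused γ-lactone spanning C5 and C6.
3. Key disconnection: γ-lactone ⇒ dihalodiene acetonide + malonic acid. The malonate α-carbon is oxidised to an electrophilic α-carbonyl radical (a one-electron enolonium equivalent) and bonds to the nucleophilic diene terminus C5; the carboxyl then closes on C6. This sets C5 and C6 in one step.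
4. Dihalodiene cis-diol ⇒ 1-bromo-2-iodobenzene by enzymatic cis-dihydroxylation, which sets C3 and C4.
5. Ring order: the carbocycle (ring A) is the original benzene ring and is never closed; the dioxolane (ring B) is formed first and the γ-lactone (ring C) second; ring C is opened in the Wittig step and ring B in the last step.

Convention: ring carbons are called C1–C6 as in the target (C1 heptenyl, C2 CH2OH, C3 and C4 cis-diol, C5 side chain, C6 hydroxyl). "Top face" is the face of the C3/C4 oxygens.

Assumption: toluene dioxygenase places the cis-diol next to the larger halogen (iodine) of 1-bromo-2-iodobenzene, as it does with other iodoarenes; the opposite outcome is handled in the fallback to step 1.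

## Route

Step 1
Reactants: 1 1-bromo-2-iodobenzene
Product: 2 (1S,2S)-4-bromo-3-iodocyclohexa-3,5-diene-1,2-diol
Conditions: E. coli JM109(pDTG601A) whole cells (toluene dioxygenase), glucose feed, air, phosphate buffer pH 6.8, 35 °C; EtOAc extraction
Reagents that add atoms: dioxygen, O=O
Why: Enzymatic arene cis-dihydroxylation (Gibson–Hudlicky reaction): the dioxygenase adds both oxygens of O2 to one face of the arene bond next to the directing halogen, giving the (1S,2S)-diol that becomes C3 and C4 of the target, as with bromo- and iodobenzene.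

Step 2
Reactants: 2 (1S,2S)-4-bromo-3-iodocyclohexa-3,5-diene-1,2-diol
Product: 3 (3aS,7aS)-5-bromo-4-iodo-2,2-dimethyl-3a,7a-dihydro-1,3-benzodioxole
Conditions: 2,2-dimethoxypropane, TsOH·H2O (cat.), acetone, 0 °C to rt; used at once
Reagents that add atoms: 2,2-dimethoxypropane, COC(C)(C)OC
Why: Acid-catalysed transketalisation closes the dioxolane on the cis-diol without touching a stereocentre, stops dehydration to the phenol and blocks the top face for step 3.

Step 3
Reactants: 3 (3aS,7aS)-5-bromo-4-iodo-2,2-dimethyl-3a,7a-dihydro-1,3-benzodioxole; 4 malonic acid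
Product: 6 bromo-iodo γ-lactone acetonide (CH2 on C5 and lactone O on C6 on the bottom face), via carboxy lactone 5 (not isolated)
Conditions: Mn(OAc)3·2H2O (2.2 equiv), Cu(OAc)2·H2O (10 mol %), KOAc, AcOH, 25 °C; then pyridine, 100 °C
Reagents that add atoms: malonic acid (4), OC(=O)CC(=O)O
Why: Manganese triacetate oxidative carbolactonization (Heiba–Dessau reaction, malonic acid variant): the trivalent-manganese enolate of malonic acid gives an electrophilic α-carbonyl radical that attacks the unsubstituted diene terminus C5 on the face opposite the acetonide, the allyl radical is oxidised by Cu(OAc)2 and the carboxyl closes on C6 from the same face, so the C5–C and C6–O bonds are set cis to each other and trans to the C4 oxygen before 5 loses CO2 on heating.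

Step 4
Reactants: 6 bromo-iodo γ-lactone acetonide
Product: 7 bromo-iodo lactol acetonide (anomer mixture)
Conditions: i-Bu2AlH (1.2 equiv), CH2Cl2, −78 °C; aq. potassium sodium tartrate
Reagents that add atoms: none
Why: DIBAL-H half-reduction of a γ-lactone stops at the aluminium hemiacetal at −78 °C and leaves the vinyl halides, the acetonide and all stereocentres untouched.

Step 5
Reactants: 7 bromo-iodo lactol acetonide; 8 ethyl 2-(triphenyl-λ5-phosphanylidene)propanoate
Product: 10 ethyl (E)-enoate with free C6–OH (C1–Br and C2–I retained), via hydroxy aldehyde 9 (not isolated)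
Conditions: 8 (2.5 equiv), PhCO2H (cat.), toluene, 80 °C
Reagents that add atoms: ethyl 2-(triphenyl-λ5-phosphanylidene)propanoate (8), CCOC(=O)C(C)=P(c1ccccc1)(c1ccccc1)c1ccccc1
Why: Wittig olefination of the lactol through its open hydroxy aldehyde with a stabilised α-methyl ylide gives the (E)-trisubstituted enoate and frees the C6 hydroxyl; the trisubstituted enoate is too poor an acceptor for oxa-Michael closure under these neutral conditions.

Step 6
Reactants: 10 ethyl (E)-enoate (C1–Br, C2–I); 11 (tributylstannyl)methanol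
Product: 12 C2-hydroxymethyl vinyl bromide
Conditions: 11 (1.5 equiv), Pd2(dba)3 (5 mol %), AsPh3 (20 mol %), CuI (10 mol %), NMP, 50 °C
Reagents that add atoms: (tributylstannyl)methanol (11), OC[Sn](CCCC)(CCCC)CCCC
Why: Migita–Kosugi–Stille coupling: zerovalent palladium inserts into the vinyl C–I bond far faster than into the neighbouring C–Br bond, so CH2OH goes onto C2 only and no stereocentre is involved.

Step 7
Reactants: 12 C2-hydroxymethyl vinyl bromide; 13 (E)-hept-1-en-1-ylboronic acid
Product: 14 ethyl ester acetonide of pestallic acid P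
Conditions: 13 (1.5 equiv), Pd(OAc)2 (5 mol %), SPhos (10 mol %), K3PO4, THF/H2O (10:1), 50 °C
Reagents that add atoms: (E)-hept-1-en-1-ylboronic acid (13), CCCCC/C=C/B(O)O
Why: Suzuki–Miyaura coupling of the remaining tetrasubstituted vinyl bromide proceeds with retention of both alkene geometries, the bulky electron-rich SPhos ligand overcoming the hindrance; the free hydroxyls and the enoate are tolerated.

Step 8
Reactants: 14 ethyl ester acetonide of pestallic acid P
Product: 16 pestallic acid P, via acetonide acid 15 (not isolated)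
Conditions: LiOH·H2O (3 equiv), THF/MeOH/H2O, 25 °C; concentrate; then AcOH/H2O (4:1), 40 °C
Reagents that add atoms: lithium hydroxide, [Li+].[OH-]
Why: Saponification of the ethyl enoate followed in the same flask by acetal hydrolysis in aqueous acetic acid (weak enough to spare the dienylic C3 alcohol) frees the acid and the cis-diol without touching a stereocentre.

## Compound list

1 | 1-bromo-2-iodobenzene | Brc1ccccc1I | starting material
2 | (1S,2S)-4-bromo-3-iodocyclohexa-3,5-diene-1,2-diol | BrC1=C(I)[C@@H](O)[C@@H](O)C=C1 | intermediate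
3 | (3aS,7aS)-5-bromo-4-iodo-2,2-dimethyl-3a,7a-dihydro-1,3-benzodioxole | BrC1=C(I)[C@H]2OC(C)(C)O[C@H]2C=C1 | intermediate
4 | malonic acid | OC(=O)CC(=O)O | starting material
5 | carboxy lactone: C1-bromo-C2-iodo cyclohexene, C3/C4 acetonide on the top face, cis-fused 2-oxotetrahydrofuran-3-carboxylic acid on the bottom face (C on C5, O on C6), epimer mixture at the carboxyl-bearing carbon | BrC1=C(I)[C@H]2OC(C)(C)O[C@H]2[C@@H]3C(C(=O)O)C(=O)O[C@H]13 | intermediate (not isolated)
6 | bromo-iodo γ-lactone acetonide: as 5 without the carboxyl group (CH2 on C5, lactone O on C6, both on the bottom face) | BrC1=C(I)[C@H]2OC(C)(C)O[C@H]2[C@@H]3CC(=O)O[C@H]13 | intermediate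
7 | bromo-iodo lactol acetonide (anomer mixture) | BrC1=C(I)[C@H]2OC(C)(C)O[C@H]2[C@@H]3CC(O)O[C@H]13 | intermediate
8 | ethyl 2-(triphenyl-λ5-phosphanylidene)propanoate | CCOC(=O)C(C)=P(c1ccccc1)(c1ccccc1)c1ccccc1 | starting material
9 | hydroxy aldehyde: open form of 7, C5–CH2CHO and C6–OH both on the bottom face | BrC1=C(I)[C@H]2OC(C)(C)O[C@H]2[C@H](CC=O)[C@@H]1O | intermediate (not isolated)
10 | ethyl (E)-4-(ring-C5)-2-methylbut-2-enoate of the C1-bromo-C2-iodo acetonide, free C6–OH cis to the side chain | BrC1=C(I)[C@H]2OC(C)(C)O[C@H]2[C@H](C/C=C(\C)C(=O)OCC)[C@@H]1O | intermediate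
11 | (tributylstannyl)methanol | OC[Sn](CCCC)(CCCC)CCCC | starting material
12 | as 10 with CH2OH in place of iodine on C2 (C1–Br retained) | BrC1=C(CO)[C@H]2OC(C)(C)O[C@H]2[C@H](C/C=C(\C)C(=O)OCC)[C@@H]1O | intermediate
13 | (E)-hept-1-en-1-ylboronic acid | CCCCC/C=C/B(O)O | starting material
14 | ethyl ester, C3/C4-O-isopropylidene acetal of pestallic acid P | CCCCC/C=C/C1=C(CO)[C@H]2OC(C)(C)O[C@H]2[C@H](C/C=C(\C)C(=O)OCC)[C@@H]1O | intermediate
15 | C3/C4-O-isopropylidene acetal of pestallic acid P (free acid) | CCCCC/C=C/C1=C(CO)[C@H]2OC(C)(C)O[C@H]2[C@H](C/C=C(\C)C(=O)O)[C@@H]1O | intermediate (not isolated)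
16 | pestallic acid P, (E)-4-[(1R,2S,5R,6S)-3-[(E)-hept-1-enyl]-2,5,6-trihydroxy-4-(hydroxymethyl)cyclohex-3-en-1-yl]-2-methylbut-2-enoic acid | CCCCC/C=C/C1=C(CO)[C@@H](O)[C@@H](O)[C@H](C/C=C(\C)C(=O)O)[C@@H]1O | target

## Step count and risks

Total step count: 8. Longest linear sequence: 8 steps (1 to 16); compounds 4, 8, 11 and 13 are bought.

The three steps most likely to fail:

Step 1 (regiochemistry and productivity of the enzymatic dihydroxylation on an ortho-dihalobenzene). Fallback, setting out from 1 and returning at 14: if the enzyme hydroxylates next to bromine, the regioisomer is carried through with the two couplings in reverse order. The diol obtained is (1S,2S)-3-bromo-4-iodocyclohexa-3,5-diene-1,2-diol F1. Acetonide formation gives (3aS,7aS)-4-bromo-5-iodo-2,2-dimethyl-3a,7a-dihydro-1,3-benzodioxole F2. The same manganese triacetate carbolactonization with 4 gives the regioisomeric carboxy lactone F3 and, after loss of CO2, the iodo-bromo γ-lactone F4. DIBAL-H gives the lactol F5, and Wittig olefination with 8 through the open hydroxy aldehyde F6 gives the enoate F7, which now has iodine on C1 and bromine on C2. Suzuki coupling with 13 at the C–I bond (Pd(dppf)Cl2, K3PO4, THF/H2O, rt) gives the C1-heptenyl C2-bromide F8. Stille hydroxymethylation with 11 at the remaining C–Br bond (Pd(PPh3)4, dioxane, 90 °C) gives 14.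

Step 3 (the key radical carbolactonization on an acid- and heat-sensitive dihalodiene). Fallback, setting out from 3 and returning at 6: the two-carbon unit is delivered by a carbenoid instead of a radical. Rh2(OAc)4-catalysed cyclopropanation of the C5=C6 bond of 3 with ethyl diazoacetate, on the face opposite the acetonide, gives the vinylcyclopropane ethyl ester F9. LiOH saponification gives the vinylcyclopropane acid F10. Camphorsulfonic acid in CH2Cl2 then cleaves the allylic C6–C bond of the cyclopropane and the carboxyl captures C6 from the same face, giving 6.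

Step 6 (transfer of the sp3 hydroxymethyl group to a hindered tetrasubstituted vinyl iodide without touching the C–Br bond). Fallback, setting out from 6 and returning at 12: the CH2OH carbon is brought in as carbon monoxide before the reduction. Methoxycarbonylation of the C–I bond of 6 (Pd(OAc)2, PPh3, CO 1 atm, MeOH, Et3N, DMF, 40 °C) gives the bromo methyl ester lactone F11. DIBAL-H (4 equiv, CH2Cl2, −78 °C) reduces the lactone to the lactol and the conjugated ester to the allylic alcohol in one operation, giving the hydroxymethyl lactol F12. Wittig olefination with 8 through the open hydroxy aldehyde F13 gives 12.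

Further compounds

F1 | step 1 | (1S,2S)-3-bromo-4-iodocyclohexa-3,5-diene-1,2-diol | IC1=C(Br)[C@@H](O)[C@@H](O)C=C1
F2 | step 1 | (3aS,7aS)-4-bromo-5-iodo-2,2-dimethyl-3a,7a-dihydro-1,3-benzodioxole | IC1=C(Br)[C@H]2OC(C)(C)O[C@H]2C=C1
F3 | step 1 | regioisomeric carboxy lactone (I on C1, Br on C2), epimer mixture at the carboxyl-bearing carbon | IC1=C(Br)[C@H]2OC(C)(C)O[C@H]2[C@@H]3C(C(=O)O)C(=O)O[C@H]13
F4 | step 1 | iodo-bromo γ-lactone acetonide (I on C1, Br on C2) | IC1=C(Br)[C@H]2OC(C)(C)O[C@H]2[C@@H]3CC(=O)O[C@H]13
F5 | step 1 | iodo-bromo lactol acetonide (anomer mixture) | IC1=C(Br)[C@H]2OC(C)(C)O[C@H]2[C@@H]3CC(O)O[C@H]13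
F6 | step 1 | open hydroxy aldehyde of F5 | IC1=C(Br)[C@H]2OC(C)(C)O[C@H]2[C@H](CC=O)[C@@H]1O
F7 | step 1 | ethyl (E)-enoate with C1–I and C2–Br, free C6–OH | IC1=C(Br)[C@H]2OC(C)(C)O[C@H]2[C@H](C/C=C(\C)C(=O)OCC)[C@@H]1O
F8 | step 1 | C1-[(E)-hept-1-enyl] C2-bromide ethyl ester acetonide | CCCCC/C=C/C1=C(Br)[C@H]2OC(C)(C)O[C@H]2[C@H](C/C=C(\C)C(=O)OCC)[C@@H]1O
F9 | step 3 | vinylcyclopropane ethyl ester (cyclopropane on C5/C6, bottom face; epimer mixture at the ester carbon) | BrC1=C(I)[C@H]2OC(C)(C)O[C@H]2[C@@H]3C(C(=O)OCC)[C@H]13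
F10 | step 3 | vinylcyclopropane carboxylic acid | BrC1=C(I)[C@H]2OC(C)(C)O[C@H]2[C@@H]3C(C(=O)O)[C@H]13
F11 | step 6 | C1-bromo C2-methoxycarbonyl γ-lactone acetonide | BrC1=C(C(=O)OC)[C@H]2OC(C)(C)O[C@H]2[C@@H]3CC(=O)O[C@H]13
F12 | step 6 | C1-bromo C2-hydroxymethyl lactol acetonide (anomer mixture) | BrC1=C(CO)[C@H]2OC(C)(C)O[C@H]2[C@@H]3CC(O)O[C@H]13
F13 | step 6 | open hydroxy aldehyde of F12 | BrC1=C(CO)[C@H]2OC(C)(C)O[C@H]2[C@H](CC=O)[C@@H]1O
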